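## The problem

Compound 17, (2S)-5-hydroxy-8-prenyl-7-(prenyloxy)flavanone (prenyl = 3-methylbut-2-en-1-yl), is a chroman-4-one in which aromatic ring A is fused through C4a–C8a to the oxygen heterocycle ring C, which carries the phenyl ring B at C2. Ring A is fully differentiated: a free 5-hydroxyl hydrogen-bonded to the C4 carbonyl, a prenyl ether at O7, a carbon-bound prenyl group at C8 and hydrogen only at C6, so the prenyl group must reach C8 and not C6 and the two phenolic oxygens must end up differently substituted. C2 (S) is the only stereocentre, so there is no second centre to relay from and it has to be set by reagent control. It is also fragile: the C2–O1 bond is benzylic and β to the C4 carbonyl, so any base or Lewis acid able to open ring C by retro-oxa-Michael reaction racemises it. The two prenyl groups exclude hydrogenation, strong protic or Lewis acids (ether cleavage, hydration, chroman formation) and zerovalent palladium (allyl transfer), which narrows the choice of protecting groups and of ring-closing methods. The feature that makes the key step possible is that O1 is bonded both to the stereogenic C2 and to the aromatic carbon C8a, so forming O1–C8a from an aryl bromide and a C2 carbinol closes ring C without touching any of the four bonds at C2. A second feature, the peri relation of the C4 carbonyl and O5, allows a chelating Lewis acid to move a prenyl group from O5 to the para carbon C8, which writes the 5-hydroxy/8-prenyl pattern from a simple bis(prenyl ether).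

## Retrosynthesis

**17 to 14.** The C8–CH2 bond of the carbon-bound prenyl group is cut and the group is returned to O5, giving (2S)-5,7-bis(prenyloxy)flavanone 14. Direct prenylation of a ring A phenol would give C6, C8 and oxygen products side by side. Carrying the C8 prenyl group from the start would force the two oxygens to be distinguished early and would put a second ortho substituent beside the bromide used for ring closure. Precursor 14 has two identical ether groups and no free phenol. The forward step must activate only the 5-ether and pass through dienones 15 and 16 to C8 without disturbing the 7-ether or C2.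

**14 to 13 to 12.** No skeletal bond is cut here. The C4 carbonyl is traced back to alcohol 13 and its silyl ether 12. With the ketone in place during ring closure, the open-chain precursor would be a β-oxygenated ketone open to retro-aldol cleavage and β-elimination, both of which destroy C2. A C4 silyl ether removes these pathways at the cost of two simple steps (desilylation, oxidation), and both C4 epimers converge on 14.

**12 to 11.** The O1–C8a bond is cut, giving bromo alcohol 11. Cutting O1–C2 instead would make the bond at the stereocentre itself, so the configuration would depend on clean inversion or on a reversible conjugate addition. Cutting C4–C4a would require a regioselective acylation of ring A. The chosen cut leaves C2 a spectator. Precursor 11 is an open chain with a 1,3-dioxygenated three-carbon unit on a bromoarene. The forward reaction must couple a secondary alkoxide with an aryl bromide faster than β-hydride loss and without harming the prenyl ethers, which points to copper.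

**11 to 9.** The C–H bond at the carbinol carbon is cut, so 11 comes from phenyl ketone 9 through borate ester 10. An aryl alkyl ketone is the best substrate class for oxazaborolidine-catalysed reduction, so the only stereocentre of the target is set here under reagent control. Ketone 9 has no stereocentre that matters. The reduction must override the racemic silyloxy-bearing carbon and leave the prenyl alkenes alone.

**9 to 8 to 5 and 6.** The silyl group is removed on paper and the C3–C4 bond (flavanone numbering) is cut in an aldol sense. This gives aldehyde 5 and acetophenone 6, the latter used as its lithium enolate 7. This places the phenyl ketone where the reduction needs it and the oxygen at C4 where the carbonyl will be. Both fragments are simple, and the aldehyde cannot enolise. The aldol adduct 8 must be trapped before it reverts or dehydrates.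

**5 to 3 and 4; 3 to 1.** The two ether O–C bonds are cut to two equivalents of prenyl bromide 4 and dihydroxy aldehyde 3. The formyl C–C bond is cut to 5-bromobenzene-1,3-diol 1, formylated through iminium salt 2. The bromine of 1 already sits where C8a needs its leaving group. Formylation must go to the carbon flanked by hydroxyl and bromine, and is done before prenylation because the acidic conditions would not spare the ethers.

## Roads not taken

**Alternative 1:** This cut removes ring A entirely and builds it on an enantiopure ring C. The precursor is diazoketone A2, (2S)-6-(2-diazo-5-methylhex-4-enoyl)-2-phenyl-2,3-dihydro-4H-pyran-4-one. It would be irradiated with (triisopropylsiloxy)ethyne A3. Wolff rearrangement, [2+2] capture by A3, four-electron ring opening and six-electron ring closure would form C5–C6, C7–C8 and C4a–C5 (C8–C8a arises in the 1,2-shift of the Wolff rearrangement). The product would be A1, (S)-5-hydroxy-8-prenyl-7-(triisopropylsiloxy)flavanone. Desilylation and prenylation at O7 would then give 17.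
- Merits: the ring A pattern is fixed by construction. The 5-hydroxyl is free, O7 is differentiated and the prenyl group cannot end at C6. In this respect the road is better than the chosen one, whose last step rests on a selective migration.
- Weak points: A2 is itself a multistep target, needing a 6-acyl dihydropyranone with the C2 centre and then a diazo group on a substituted carbon. Its C2–O1 bond is β to the ring carbonyl through the whole sequence. The enone chromophore competes for the light. The prenyl alkene lies within reach of the reactive centres generated on photolysis. A3 is thermally and hydrolytically delicate.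
- Comparison: the chosen plan sets against this a commercial ring A precursor, no diazo compound or photochemistry, and a stereocentre made by a robust reduction. It accepts the regiochemical risk of step 9 in exchange.

**Alternative 2:** This cut is C2–C3. Rh2(PTTL)4 (dirhodium tetrakis[N-phthaloyl-tert-leucinate], divalent rhodium), its enantiomer chosen for the (S) configuration at C2, would decompose diazoketone A5, 2-diazo-1-[2,4,6-tris(benzyloxy)phenyl]ethanone. The carbene carbon C3 would insert into one enantiotopic benzylic C–H bond of an ortho benzyloxy group, closing ring C and giving A4, (S)-5,7-bis(benzyloxy)flavanone.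
- Merits: the stereocentre and ring C are formed together, catalytically, from an achiral precursor only a few steps from a phloroglucinol-derived acid. The flavanone core is reached in fewer steps than in the chosen route, and this is conceded.
- Weak points: a carbene with only an acyl substituent is unselective. Attack by the neighbouring ether oxygen followed by a 1,2-benzyl shift would contract the new ring to five members. Addition to the benzyl ring is a further diversion. The enantioselectivity of this particular insertion is uncertain. The benzyl groups are obligatory participants, so both ethers of A4 would have to be exchanged for prenyl ethers afterwards, by hydrogenolysis next to the benzylic C2–O1 bond and then alkylation of the chelated 5-hydroxyl, before the same prenyl shift. The overall count is then no shorter.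
- Comparison: the chosen plan sets against it the predictable enantioselectivity of an aryl ketone reduction and prenyl ethers carried unchanged from step 2.

**Alternative 3:** This cuts C4–C4a and O1–C8a in one operation. 2-Fluoro-4,6-bis(prenyloxy)phenyllithium A8 would add to the carbonyl of (S)-4-phenyloxetan-2-one A7. The four-membered ring would open to a lithium alkoxide, which on warming would displace the ortho fluoride. The product A6, (S)-5,7-bis(prenyloxy)flavanone, is the same compound as 14.
- Merits: it is by far the most convergent road. One flask would reach the compound that the chosen route reaches only after eight steps, and it uses the same retentive O1–C8a closure.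
- Weak points: lithiation must occur between fluorine and one ether oxygen, not between the two ethers. A8 can lose fluoride to an aryne and can trigger anionic rearrangement of its prenyl ethers. A7 can be attacked at the benzylic C4 instead of the carbonyl. The ring-opened species is a ketone exposed to more A8 and also the β-alkoxide of a ketone, so retro-aldol cleavage and β-elimination, the two processes that erase C2, are open just when warming is needed.
- Comparison: if every branch point went the right way, this road would be clearly superior in step count. The chosen plan sets against it that C2 is never carried as the β-alkoxide of a ketone and that each step is a single transformation with close precedent.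

Key step: step 6

Remark: prenyl = 3-methylbut-2-en-1-yl and TBS = tert-butyldimethylsilyl. Flavanone numbering (O1, C2, C3, C4, C4a, C5 to C8, C8a) is also used for the open-chain precursors, where the carbinol carbon C1 of the propane chain becomes C2 and C3 becomes C4. The carbon that becomes C4 is deliberately carried as a mixture of both configurations because it ends as the carbonyl group.

## Route

Step 1
Reactants: 1 5-bromobenzene-1,3-diol
Product: 3 2-bromo-4,6-dihydroxybenzaldehyde, via iminium chloride 2 (not isolated)
Conditions: POCl3, DMF, MeCN, 0 °C to rt; then H2O, 50 °C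
Reagents that add atoms: N,N-dimethylformamide, CN(C)C=O (formyl carbon); water, O (carbonyl oxygen)
Why: Vilsmeier–Haack formylation; the chloroiminium ion should attack the ring carbon para to one hydroxyl and ortho to the other (flanked by OH and Br), as 5-substituted resorcinols do, and not the more crowded carbon between the two hydroxyls; hydrolysis of iminium salt 2 releases the aldehyde.

Step 2
Reactants: 3 2-bromo-4,6-dihydroxybenzaldehyde; 4 prenyl bromide (1-bromo-3-methylbut-2-ene), used in excess (2.5 equiv)
Product: 5 2-bromo-4,6-bis(prenyloxy)benzaldehyde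
Conditions: 4 (2.5 equiv), K2CO3 (3 equiv), DMF, rt to 50 °C
Reagents that add atoms: prenyl bromide (second equivalent of 4), CC(C)=CCBr
Why: Twofold Williamson ether synthesis that consumes two equivalents of 4, one for each phenol; carbonate in a dipolar aprotic solvent favours alkylation on oxygen over carbon, and gentle warming with excess 4 brings the hydrogen-bonded 6-hydroxyl to full conversion.

Step 3
Reactants: 5 2-bromo-4,6-bis(prenyloxy)benzaldehyde; 6 acetophenone
Product: 8 rac-3-[2-bromo-4,6-bis(prenyloxy)phenyl]-3-hydroxy-1-phenylpropan-1-one, via lithium 1-phenylethenolate 7 (not isolated)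
Conditions: LiN(i-Pr)2 (LDA), THF, −78 °C (6 to 7); then 5, −78 °C; AcOH quench at −78 °C
Reagents that add atoms: none
Why: Directed aldol addition of a preformed lithium enolate to a non-enolisable aldehyde; the cold acidic quench should prevent reversal and dehydration, and the new carbinol centre is left racemic on purpose because it becomes the C4 carbonyl.

Step 4
Reactants: 8 rac-3-[2-bromo-4,6-bis(prenyloxy)phenyl]-3-hydroxy-1-phenylpropan-1-one
Product: 9 rac-3-[2-bromo-4,6-bis(prenyloxy)phenyl]-3-(tert-butyldimethylsilyloxy)-1-phenylpropan-1-one
Conditions: TBSOTf, 2,6-lutidine, CH2Cl2, −78 to 0 °C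
Reagents that add atoms: tert-butyldimethylsilyl triflate (TBSOTf), CC(C)(C)[Si](C)(C)OS(=O)(=O)C(F)(F)F
Why: Silyl triflate silylation of a hindered secondary alcohol; the hindered, non-nucleophilic base and low temperature should avoid β-elimination, and the silyl ether closes the retro-aldol channel for the steps that follow.

Step 5
Reactants: 9 rac-3-[2-bromo-4,6-bis(prenyloxy)phenyl]-3-(tert-butyldimethylsilyloxy)-1-phenylpropan-1-one
Product: 11 (1S)-3-[2-bromo-4,6-bis(prenyloxy)phenyl]-3-(tert-butyldimethylsilyloxy)-1-phenylpropan-1-ol (both C3 epimers), via catechol borate ester 10 (not isolated)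
Conditions: (R)-2-methyl-CBS-oxazaborolidine [(3aR)-1-methyl-3,3-diphenyltetrahydro-1H,3H-pyrrolo[1,2-c][1,3,2]oxazaborole] (20 mol %), catecholborane, toluene, −78 to −40 °C; then aq NaOH work-up
Reagents that add atoms: none
Why: Corey–Bakshi–Shibata reduction; the ketone binds the catalyst with phenyl as the large group and the CH2 chain as the small one, so the (R)-catalyst should deliver hydride to give the (S)-carbinol in both C3 series (the same sense in which it gives (S)-1-phenylethanol from acetophenone), and catecholborane is chosen over BH3 so that the prenyl alkenes are not hydroborated.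

Step 6
Reactants: 11 (1S)-3-[2-bromo-4,6-bis(prenyloxy)phenyl]-3-(tert-butyldimethylsilyloxy)-1-phenylpropan-1-ol (both C3 epimers)
Product: 12 (2S)-4-(tert-butyldimethylsilyloxy)-5,7-bis(prenyloxy)flavan (both C4 epimers)
Conditions: CuI (monovalent copper, 10 mol %), 3,4,7,8-tetramethyl-1,10-phenanthroline (20 mol %), Cs2CO3, toluene, 110 °C, argon
Reagents that add atoms: none
Why: Ullmann-type intramolecular O-arylation, the known copper route from secondary 3-(2-haloaryl)propan-1-ols to 2-substituted chromans. Cs2CO3 turns the C2 hydroxyl into an alkoxide that binds the phenanthroline-ligated copper (monovalent) centre; the C8a–Br bond then adds to copper, and C–O reductive elimination forms O1–C8a and returns monovalent copper. Ring C closes as a six-membered ring by formal 6-exo attack of oxygen on C8a, at the metal through a seven-membered aryl–copper alkoxide chelate that contracts on reductive elimination. No stereocentre is created: only the O–H bond at C2 reacts, so the (S) configuration from step 5 is retained, and the C4 epimer mixture passes through unchanged. The step needs C–O coupling to outrun β-hydride loss from the copper alkoxide, which would reduce the bromide and oxidise the carbinol; intramolecularity, the chelating ligand and an aprotic, oxygen-free medium favour coupling. The bromide has a single ortho substituent and both alkoxy groups are meta to it, so the C–Br bond is neither blocked nor electronically deactivated. The C4 silyl ether keeps that oxygen off copper and excludes retro-aldol and elimination pathways, and copper, unlike zerovalent palladium, does not ionise the aryl prenyl ethers.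

Step 7
Reactants: 12 (2S)-4-(tert-butyldimethylsilyloxy)-5,7-bis(prenyloxy)flavan (both C4 epimers)
Product: 13 (2S)-5,7-bis(prenyloxy)flavan-4-ol (both C4 epimers)
Conditions: Bu4NF (TBAF), THF, 0 °C to rt
Reagents that add atoms: none
Why: Fluoride desilylation; the non-acidic medium protects the electron-rich, easily ionised benzylic C4–O bond and the prenyl ethers, and C2 is not involved.

Step 8
Reactants: 13 (2S)-5,7-bis(prenyloxy)flavan-4-ol (both C4 epimers)
Product: 14 (2S)-5,7-bis(prenyloxy)flavanone
Conditions: Dess–Martin periodinane, NaHCO3, CH2Cl2, 0 °C to rt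
Reagents that add atoms: none
Why: Dess–Martin oxidation of a secondary benzylic alcohol under buffered, neutral conditions; both C4 epimers converge on one ketone, and no base strong enough to open ring C is present, so C2 should stay (S).

Step 9
Reactants: 14 (2S)-5,7-bis(prenyloxy)flavanone
Product: 17 (2S)-5-hydroxy-8-prenyl-7-(prenyloxy)flavanone (CNP0292726.1), via C6 dienone 15 (not isolated), via C8 dienone 16 (not isolated)
Conditions: Eu(fod)3 [tris(6,6,7,7,8,8,8-heptafluoro-2,2-dimethyloctane-3,5-dionato)europium, trivalent europium] (10 mol %), NaHCO3, PhCl, 85 °C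
Reagents that add atoms: none
Why: Lewis-acid-catalysed aromatic para-Claisen–Cope rearrangement, known for 5-O-prenyl flavanones; trivalent europium chelates the C4 carbonyl and the peri ether oxygen O5, so only the 5-ether is activated, a [3,3] shift to C6 gives 15 with a reversed (1,1-dimethylallyl) group, a second [3,3] shift carries it to C8 as a normal prenyl group in 16, and enolisation gives the hydrogen-bonded 5-phenol, while the unchelated 7-ether and C2 are not touched.

## Compound list

1 | 5-bromobenzene-1,3-diol | Oc1cc(O)cc(Br)c1 | starting material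
2 | N-[(2-bromo-4,6-dihydroxyphenyl)methylidene]-N-methylmethanaminium chloride | C[N+](C)=Cc1c(O)cc(O)cc1Br.[Cl-] | intermediate
3 | 2-bromo-4,6-dihydroxybenzaldehyde | O=Cc1c(O)cc(O)cc1Br | intermediate
4 | prenyl bromide (1-bromo-3-methylbut-2-ene) | CC(C)=CCBr | starting material
5 | 2-bromo-4,6-bis(prenyloxy)benzaldehyde | O=Cc1c(OCC=C(C)C)cc(OCC=C(C)C)cc1Br | intermediate
6 | acetophenone | CC(=O)c1ccccc1 | starting material
7 | lithium 1-phenylethenolate | [Li+].[O-]C(=C)c1ccccc1 | intermediate
8 | rac-3-[2-bromo-4,6-bis(prenyloxy)phenyl]-3-hydroxy-1-phenylpropan-1-one | O=C(CC(O)c1c(Br)cc(OCC=C(C)C)cc1OCC=C(C)C)c1ccccc1 | intermediate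
9 | rac-3-[2-bromo-4,6-bis(prenyloxy)phenyl]-3-(tert-butyldimethylsilyloxy)-1-phenylpropan-1-one | O=C(CC(O[Si](C)(C)C(C)(C)C)c1c(Br)cc(OCC=C(C)C)cc1OCC=C(C)C)c1ccccc1 | intermediate
10 | 2-{(1S)-3-[2-bromo-4,6-bis(prenyloxy)phenyl]-3-(tert-butyldimethylsilyloxy)-1-phenylpropoxy}-1,3,2-benzodioxaborole (both C3 epimers) | c1ccc2OB(O[C@H](c3ccccc3)CC(O[Si](C)(C)C(C)(C)C)c3c(Br)cc(OCC=C(C)C)cc3OCC=C(C)C)Oc2c1 | intermediate
11 | (1S)-3-[2-bromo-4,6-bis(prenyloxy)phenyl]-3-(tert-butyldimethylsilyloxy)-1-phenylpropan-1-ol (both C3 epimers) | O[C@H](c1ccccc1)CC(O[Si](C)(C)C(C)(C)C)c1c(Br)cc(OCC=C(C)C)cc1OCC=C(C)C | intermediate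
12 | (2S)-4-(tert-butyldimethylsilyloxy)-5,7-bis(prenyloxy)flavan (both C4 epimers) | CC(C)=CCOc1cc(OCC=C(C)C)c2c(c1)O[C@H](c1ccccc1)CC2O[Si](C)(C)C(C)(C)C | intermediate
13 | (2S)-5,7-bis(prenyloxy)flavan-4-ol (both C4 epimers) | CC(C)=CCOc1cc(OCC=C(C)C)c2c(c1)O[C@H](c1ccccc1)CC2O | intermediate
14 | (2S)-5,7-bis(prenyloxy)flavanone | CC(C)=CCOc1cc(OCC=C(C)C)c2c(c1)O[C@H](c1ccccc1)CC2=O | intermediate
15 | (2S)-6-(2-methylbut-3-en-2-yl)-2-phenyl-7-(prenyloxy)-2,3-dihydro-4H-chromene-4,5(6H)-dione (C6 dienone, either C6 configuration) | C=CC(C)(C)C1C(=O)C2=C(C=C1OCC=C(C)C)O[C@H](c1ccccc1)CC2=O | intermediate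
16 | (2S)-2-phenyl-8-prenyl-7-(prenyloxy)-2,3-dihydro-4H-chromene-4,5(8H)-dione (C8 dienone, either C8 configuration) | CC(C)=CCC1C(OCC=C(C)C)=CC(=O)C2=C1O[C@H](c1ccccc1)CC2=O | intermediate
17 | (2S)-5-hydroxy-8-prenyl-7-(prenyloxy)flavanone, CNP0292726.1 | CC(C)=CCOc1cc(O)c2c(c1CC=C(C)C)O[C@H](c1ccccc1)CC2=O | target

## Step count and least certain steps

Total: 9 steps. Longest linear sequence: 9 steps, from 1 to 17; compounds 4 and 6 are commercial and enter directly.

**Step 6 (key step).**
- Most likely failure: reduction of the C–Br bond and oxidation of the carbinol through β-hydride transfer from the copper alkoxide. A hindered secondary alkoxide may also couple slowly. Under carbonate at 110 °C the silyl group may migrate from the C4 oxygen to the C2 oxygen, which withdraws the nucleophile.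
- Fallback: form O1–C2 with inversion instead of O1–C8a with retention. It sets out from 9 and comes back at 12.
  - Ketone 9 would be reduced as in step 5 but with the (S)-oxazaborolidine, giving (1R)-3-[2-bromo-4,6-bis(prenyloxy)phenyl]-3-(tert-butyldimethylsilyloxy)-1-phenylpropan-1-ol F1.
  - Bromine–lithium exchange on its lithium alkoxide (t-BuLi, THF, −78 °C) and trapping with B(OMe)3 would give 2-[(3R)-1-(tert-butyldimethylsilyloxy)-3-hydroxy-3-phenylpropyl]-3,5-bis(prenyloxy)phenylboronic acid F2.
  - Alkaline H2O2 would convert F2 into (1R)-3-[2-hydroxy-4,6-bis(prenyloxy)phenyl]-3-(tert-butyldimethylsilyloxy)-1-phenylpropan-1-ol F3.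
  - Mitsunobu cyclisation (PPh3, DIAD, THF, 0 °C) would close ring C with inversion at the carbinol carbon and give 12.

**Step 9.**
- Most likely failure: enolisation of 15 before the second shift, which would leave a reversed prenyl group at C6. The 7-ether may take part. Reversible opening of ring C under the warm Lewis acid would erode C2.
- Fallback: do the shift before ring C and C2 exist. It sets out from 5 and comes back at 17. Its cost is that the bromide then has two ortho substituents in the copper step.
  - Eu(fod)3 in PhCl at 85 °C, chelated between the formyl oxygen and the ortho ether, would give 2-bromo-6-hydroxy-3-prenyl-4-(prenyloxy)benzaldehyde F4.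
  - MOMCl with i-Pr2NEt would give 2-bromo-6-(methoxymethoxy)-3-prenyl-4-(prenyloxy)benzaldehyde F5.
  - The operations of steps 3 to 8 would then follow in the same order:
    - Aldol addition of 7 gives rac-3-[2-bromo-6-(methoxymethoxy)-3-prenyl-4-(prenyloxy)phenyl]-3-hydroxy-1-phenylpropan-1-one F6.
    - Silylation gives its tert-butyldimethylsilyl ether F7.
    - Reduction gives (1S)-3-[2-bromo-6-(methoxymethoxy)-3-prenyl-4-(prenyloxy)phenyl]-3-(tert-butyldimethylsilyloxy)-1-phenylpropan-1-ol F8.
    - Copper-catalysed closure gives (2S)-4-(tert-butyldimethylsilyloxy)-5-(methoxymethoxy)-8-prenyl-7-(prenyloxy)flavan F9.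
    - Desilylation gives (2S)-5-(methoxymethoxy)-8-prenyl-7-(prenyloxy)flavan-4-ol F10.
    - Oxidation gives (2S)-5-(methoxymethoxy)-8-prenyl-7-(prenyloxy)flavanone F11.
  - Dilute HCl in methanol at room temperature would remove the peri acetal, the most labile ether in the molecule, and give 17.

**Step 5.**
- Most likely failure: incomplete reagent control in the mismatched pairing of catalyst and the racemic silyloxy-bearing carbon, or uncatalysed background reduction. Because C4 is later oxidised, the minor carbinol epimer of one series becomes the enantiomer of the product, so the error appears as lower enantiomeric purity at C2.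
- Fallback: make the silyloxy-bearing carbon single-configured first, so that any minor carbinol epimer is a separable diastereomer. It sets out from 5 and comes back at 11, now as the single (1S,3S) epimer.
  - Aldehyde 5 would undergo an auxiliary-controlled acetate aldol with the tin enolate of 3-acetyl-(4S)-4-isopropyl-1,3-thiazolidine-2-thione (Sn(OTf)2, divalent tin, N-ethylpiperidine, CH2Cl2, −78 °C). After chromatography this would give (3S)-3-[2-bromo-4,6-bis(prenyloxy)phenyl]-3-hydroxy-1-[(4S)-4-isopropyl-2-thioxo-1,3-thiazolidin-3-yl]propan-1-one F12. It is drawn as 3S; the other C3 configuration would serve equally.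
  - TBSOTf and 2,6-lutidine would give its silyl ether F13.
  - MeNH(OMe)·HCl and imidazole would displace the auxiliary and give (3S)-3-[2-bromo-4,6-bis(prenyloxy)phenyl]-3-(tert-butyldimethylsilyloxy)-N-methoxy-N-methylpropanamide F14.
  - PhMgBr in THF at 0 °C would give (3S)-3-[2-bromo-4,6-bis(prenyloxy)phenyl]-3-(tert-butyldimethylsilyloxy)-1-phenylpropan-1-one F15, one enantiomer of 9, which is reduced as in step 5.

**Step 3.**
- Most likely failure: reversal of the aldol addition and dehydration towards the enone, during the reaction or the silylation, and low conversion of a hindered, electron-rich aldehyde.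
- Fallback: exchange the roles of the partners, so that the C–C bond is made with an amide enolate whose adduct does not revert and the phenyl ketone is made afterwards by acylation. It sets out from 5 and comes back at 9.
  - The lithium enolate of N-methoxy-N-methylacetamide (LDA, THF, −78 °C) would add to 5 and give rac-3-[2-bromo-4,6-bis(prenyloxy)phenyl]-3-hydroxy-N-methoxy-N-methylpropanamide F16.
  - TBSOTf and 2,6-lutidine would give rac-3-[2-bromo-4,6-bis(prenyloxy)phenyl]-3-(tert-butyldimethylsilyloxy)-N-methoxy-N-methylpropanamide F17.
  - PhMgBr would give 9.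

## Further compounds

F1 | step 6 | (1R)-3-[2-bromo-4,6-bis(prenyloxy)phenyl]-3-(tert-butyldimethylsilyloxy)-1-phenylpropan-1-ol (both C3 epimers) | O[C@@H](c1ccccc1)CC(O[Si](C)(C)C(C)(C)C)c1c(Br)cc(OCC=C(C)C)cc1OCC=C(C)C
F2 | step 6 | 2-[(3R)-1-(tert-butyldimethylsilyloxy)-3-hydroxy-3-phenylpropyl]-3,5-bis(prenyloxy)phenylboronic acid | O[C@@H](c1ccccc1)CC(O[Si](C)(C)C(C)(C)C)c1c(B(O)O)cc(OCC=C(C)C)cc1OCC=C(C)C
F3 | step 6 | (1R)-3-[2-hydroxy-4,6-bis(prenyloxy)phenyl]-3-(tert-butyldimethylsilyloxy)-1-phenylpropan-1-ol | O[C@@H](c1ccccc1)CC(O[Si](C)(C)C(C)(C)C)c1c(O)cc(OCC=C(C)C)cc1OCC=C(C)C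
F4 | step 9 | 2-bromo-6-hydroxy-3-prenyl-4-(prenyloxy)benzaldehyde | O=Cc1c(O)cc(OCC=C(C)C)c(CC=C(C)C)c1Br
F5 | step 9 | 2-bromo-6-(methoxymethoxy)-3-prenyl-4-(prenyloxy)benzaldehyde | O=Cc1c(OCOC)cc(OCC=C(C)C)c(CC=C(C)C)c1Br
F6 | step 9 | rac-3-[2-bromo-6-(methoxymethoxy)-3-prenyl-4-(prenyloxy)phenyl]-3-hydroxy-1-phenylpropan-1-one | O=C(CC(O)c1c(OCOC)cc(OCC=C(C)C)c(CC=C(C)C)c1Br)c1ccccc1
F7 | step 9 | rac-3-[2-bromo-6-(methoxymethoxy)-3-prenyl-4-(prenyloxy)phenyl]-3-(tert-butyldimethylsilyloxy)-1-phenylpropan-1-one | O=C(CC(O[Si](C)(C)C(C)(C)C)c1c(OCOC)cc(OCC=C(C)C)c(CC=C(C)C)c1Br)c1ccccc1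
F8 | step 9 | (1S)-3-[2-bromo-6-(methoxymethoxy)-3-prenyl-4-(prenyloxy)phenyl]-3-(tert-butyldimethylsilyloxy)-1-phenylpropan-1-ol (both C3 epimers) | O[C@H](c1ccccc1)CC(O[Si](C)(C)C(C)(C)C)c1c(OCOC)cc(OCC=C(C)C)c(CC=C(C)C)c1Br
F9 | step 9 | (2S)-4-(tert-butyldimethylsilyloxy)-5-(methoxymethoxy)-8-prenyl-7-(prenyloxy)flavan (both C4 epimers) | CC(C)=CCOc1cc(OCOC)c2c(c1CC=C(C)C)O[C@H](c1ccccc1)CC2O[Si](C)(C)C(C)(C)C
F10 | step 9 | (2S)-5-(methoxymethoxy)-8-prenyl-7-(prenyloxy)flavan-4-ol (both C4 epimers) | CC(C)=CCOc1cc(OCOC)c2c(c1CC=C(C)C)O[C@H](c1ccccc1)CC2O
F11 | step 9 | (2S)-5-(methoxymethoxy)-8-prenyl-7-(prenyloxy)flavanone | CC(C)=CCOc1cc(OCOC)c2c(c1CC=C(C)C)O[C@H](c1ccccc1)CC2=O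
F12 | step 5 | (3S)-3-[2-bromo-4,6-bis(prenyloxy)phenyl]-3-hydroxy-1-[(4S)-4-isopropyl-2-thioxo-1,3-thiazolidin-3-yl]propan-1-one | CC(C)[C@H]1CSC(=S)N1C(=O)C[C@H](O)c1c(Br)cc(OCC=C(C)C)cc1OCC=C(C)C
F13 | step 5 | (3S)-3-[2-bromo-4,6-bis(prenyloxy)phenyl]-3-(tert-butyldimethylsilyloxy)-1-[(4S)-4-isopropyl-2-thioxo-1,3-thiazolidin-3-yl]propan-1-one | CC(C)[C@H]1CSC(=S)N1C(=O)C[C@H](O[Si](C)(C)C(C)(C)C)c1c(Br)cc(OCC=C(C)C)cc1OCC=C(C)C
F14 | step 5 | (3S)-3-[2-bromo-4,6-bis(prenyloxy)phenyl]-3-(tert-butyldimethylsilyloxy)-N-methoxy-N-methylpropanamide | CON(C)C(=O)C[C@H](O[Si](C)(C)C(C)(C)C)c1c(Br)cc(OCC=C(C)C)cc1OCC=C(C)C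
F15 | step 5 | (3S)-3-[2-bromo-4,6-bis(prenyloxy)phenyl]-3-(tert-butyldimethylsilyloxy)-1-phenylpropan-1-one | O=C(C[C@H](O[Si](C)(C)C(C)(C)C)c1c(Br)cc(OCC=C(C)C)cc1OCC=C(C)C)c1ccccc1
F16 | step 3 | rac-3-[2-bromo-4,6-bis(prenyloxy)phenyl]-3-hydroxy-N-methoxy-N-methylpropanamide | CON(C)C(=O)CC(O)c1c(Br)cc(OCC=C(C)C)cc1OCC=C(C)C
F17 | step 3 | rac-3-[2-bromo-4,6-bis(prenyloxy)phenyl]-3-(tert-butyldimethylsilyloxy)-N-methoxy-N-methylpropanamide | CON(C)C(=O)CC(O[Si](C)(C)C(C)(C)C)c1c(Br)cc(OCC=C(C)C)cc1OCC=C(C)C
A1 | alternative 1 | (S)-5-hydroxy-8-prenyl-7-(triisopropylsiloxy)flavanone | CC(C)=CCc1c(O[Si](C(C)C)(C(C)C)C(C)C)cc(O)c2c1O[C@H](c1ccccc1)CC2=O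
A2 | alternative 1 | (2S)-6-(2-diazo-5-methylhex-4-enoyl)-2-phenyl-2,3-dihydro-4H-pyran-4-one | O=C(C1=CC(=O)C[C@@H](c2ccccc2)O1)C(=[N+]=[N-])CC=C(C)C
A3 | alternative 1 | (triisopropylsiloxy)ethyne | C#CO[Si](C(C)C)(C(C)C)C(C)C
A4 | alternative 2 | (S)-5,7-bis(benzyloxy)flavanone | c1ccc(COc2cc(OCc3ccccc3)c3c(c2)O[C@H](c2ccccc2)CC3=O)cc1
A5 | alternative 2 | 2-diazo-1-[2,4,6-tris(benzyloxy)phenyl]ethanone | [N-]=[N+]=CC(=O)c1c(OCc2ccccc2)cc(OCc2ccccc2)cc1OCc1ccccc1
A6 | alternative 3 | (S)-5,7-bis(prenyloxy)flavanone (identical with 14) | CC(C)=CCOc1cc(OCC=C(C)C)c2c(c1)O[C@H](c1ccccc1)CC2=O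
A7 | alternative 3 | (S)-4-phenyloxetan-2-one | O=C1C[C@@H](c2ccccc2)O1
A8 | alternative 3 | 2-fluoro-4,6-bis(prenyloxy)phenyllithium | [Li]c1c(F)cc(OCC=C(C)C)cc1OCC=C(C)C
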